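**Retrosynthetic overview**
1. Target ⇒ hexabenzyl ether 21 (global hydrogenolysis) ⇒ ketol 20; the C3 carbinol comes from hydride delivery anti to the cis 2-aryl and 4-hydroxyl groups.
2. Lower ring C (O1–C2–C3–C4–C4a–C8a) ⇒ one-atom enlargement of the five-membered ring O1–C3–C4–C4a–C8a of the (Z)-2-benzylidene-2,3-dihydrobenzofuran-3-ol 18: epoxidation of the exocyclic C2=C3 enol ether, then 1,2-shift of O1 from C3 to C2. The enabling feature is that C3 carries oxygen next to the ring oxygen O1 while C2 is a benzylic carbon of the para-oxygenated ring B, so a spiro-epoxy ether at C3 ionises at C2 and O1 can follow.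
3. 18 ⇒ 5-exo-dig cyclisation of an ortho-hydroxyaryl propargylic alcohol; its carbinol centre (future C4) is the only catalyst-set stereocentre of the lower unit (asymmetric alkynylation of 13), and C2 and C3 are relayed from it.
4. Interflavan C4–C6 bond ⇒ Friedel–Crafts alkylation of 2,3-bis(benzyloxy)phenol (para to OH) by the flavan-4-yl cation from 7, before the lower heterocycle exists; ortho-formylation then supplies C4.
5. Upper unit ⇒ flavanone 6 by Pd-catalysed asymmetric conjugate addition to chromone 4. Ring order: upper pyranone, lower furan ring, then its enlargement to the lower pyran ring.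

Key step: step 11

Assumption: 1, 5, 8 and 14 are purchased; the ligand enantiomers in steps 3 and 9 are chosen on the model of unsubstituted chromone and benzaldehyde, and the antipode is taken if the sense of induction differs.
Abbreviations: Bn = benzyl; TBS = tert-butyldimethylsilyl; ArB = 4-(benzyloxy)phenyl; Fl = (2S)-7,8-bis(benzyloxy)-2-[4-(benzyloxy)phenyl]chroman-4-yl, bonded through C4 with 2,4-trans geometry (its C4 descriptor reads S in 11 and 22 and R in 12–21 only because the CIP ranking of the two aryl groups on C4 changes).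

**Step 1**
Reactants: 1 1-(2,3,4-trihydroxyphenyl)ethan-1-one
Product: 2 1-[3,4-bis(benzyloxy)-2-hydroxyphenyl]ethan-1-one
Conditions: BnBr (2.1 equiv), K2CO3, acetone, reflux
Reagents that add atoms: benzyl bromide, BrCc1ccccc1
Why: Williamson etherification under mild base should leave the 2-hydroxyl free because it is hydrogen-bonded to the acetyl carbonyl and is the least reactive of the three; no stereocentre is formed.

**Step 2**
Reactants: 2 1-[3,4-bis(benzyloxy)-2-hydroxyphenyl]ethan-1-one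
Product: 4 7,8-bis(benzyloxy)-4H-chromen-4-one, via enaminone 3 (not isolated)
Conditions: Me2NCH(OMe)2, toluene, 100 °C; then AcOH, 80 °C
Reagents that add atoms: N,N-dimethylformamide dimethyl acetal, COC(OC)N(C)C
Why: Condensation of the methyl ketone with the amide acetal gives the enaminone, and acid-mediated addition–elimination by the phenol (loss of dimethylamine) closes the γ-pyranone, the standard enaminone chromone synthesis; no stereocentre is formed.

**Step 3**
Reactants: 4 7,8-bis(benzyloxy)-4H-chromen-4-one; 5 [4-(benzyloxy)phenyl]boronic acid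
Product: 6 (2S)-7,8-bis(benzyloxy)-2-[4-(benzyloxy)phenyl]chroman-4-one
Conditions: Pd(OCOCF3)2 (5 mol%), (R)-t-BuPyOx (6 mol%), NH4PF6 (30 mol%), H2O (5 equiv), ClCH2CH2Cl, 60 °C
Reagents that add atoms: none
Why: Palladium-catalysed asymmetric conjugate addition of an arylboronic acid to a chromone with a pyridine–oxazoline ligand is an established route to 2-arylchroman-4-ones; the ligand selects the enone face and should set C2 of the upper unit as S, and the base-free medium avoids retro-oxa-Michael racemisation.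

**Step 4**
Reactants: 6 (2S)-flavanone
Product: 7 (2S,4S)-7,8-bis(benzyloxy)-2-[4-(benzyloxy)phenyl]chroman-4-ol (2,4-cis)
Conditions: NaBH4, THF–MeOH, 0 °C
Reagents that add atoms: none
Why: Borohydride reduction of a flavanone proceeds by axial hydride delivery to give the 2,4-cis alcohol; the C4 configuration is inconsequential because this centre is ionised in step 6.

**Step 5**
Reactants: 8 2,3-bis(benzyloxy)benzaldehyde
Product: 10 2,3-bis(benzyloxy)phenol, via aryl formate 9 (not isolated)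
Conditions: mCPBA, CH2Cl2, rt; then K2CO3 (cat.), MeOH, rt
Reagents that add atoms: 3-chloroperoxybenzoic acid, O=C(OO)c1cccc(Cl)c1
Why: Dakin-type Baeyer–Villiger oxidation, in which the electron-rich aryl group migrates to give the aryl formate that is then cleaved by methanolysis; no stereocentre is formed.

**Step 6**
Reactants: 7 (2S,4S)-flavan-4-ol; 10 2,3-bis(benzyloxy)phenol
Product: 11 2,3-bis(benzyloxy)-4-Fl-phenol (upper unit 2S,4S; 2,4-trans)
Conditions: 10 (3 equiv), BF3·OEt2 (20 mol%), CH2Cl2, −78 → −30 °C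
Reagents that add atoms: none
Why: Friedel–Crafts alkylation in which BF3·OEt2 ionises the flavan-4-ol to a cation stabilised by O1 and the 7-benzyloxy group, the excess free phenol takes it up para to its hydroxyl (ortho to a benzyloxy group) and so outcompetes self-condensation, and pseudo-axial attack on the half-chair cation with the 2-aryl group pseudo-equatorial should set the upper C4 centre 2,4-trans.

**Step 7**
Reactants: 11 2,3-bis(benzyloxy)-4-Fl-phenol
Product: 12 3,4-bis(benzyloxy)-5-Fl-2-hydroxybenzaldehyde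
Conditions: MgCl2, Et3N, (CH2O)n, MeCN, 80 °C
Reagents that add atoms: paraformaldehyde (as formaldehyde), C=O
Why: Phenoxide-directed ortho-formylation with MgCl2/Et3N/paraformaldehyde (Casnati–Skattebøl) can react only at the single free position ortho to the phenol, the carbon that becomes C4a; no stereocentre is formed.

**Step 8**
Reactants: 12 3,4-bis(benzyloxy)-5-Fl-2-hydroxybenzaldehyde
Product: 13 3,4-bis(benzyloxy)-5-Fl-2-(TBS-oxy)benzaldehyde
Conditions: TBSCl, imidazole, DMF, rt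
Reagents that add atoms: tert-butyldimethylsilyl chloride, CC(C)(C)[Si](C)(C)Cl
Why: Silylation masks the acidic, chelating phenol for the organozinc addition; no stereocentre is formed.

**Step 9**
Reactants: 13 silyl-protected salicylaldehyde; 14 1-(benzyloxy)-4-ethynylbenzene
Product: 16 (1S)-1-[3,4-bis(benzyloxy)-5-Fl-2-(TBS-oxy)phenyl]-3-ArB-prop-2-yn-1-ol, via alkynylzinc reagent 15 (not isolated)
Conditions: 14, ZnEt2, toluene, 110 °C; then (S)-BINOL (20 mol%), Ti(OiPr)4 (50 mol%), 13, CH2Cl2, rt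
Reagents that add atoms: none
Why: Catalytic asymmetric alkynylation of an aromatic aldehyde by an alkynylzinc reagent under BINOL–Ti(OiPr)4 control, in which the (S)-ligand should direct the alkynyl group to the aldehyde face that gives the (S)-carbinol, the future C4 of the lower unit and its only catalyst-set centre.

**Step 10**
Reactants: 16 (1S)-propargylic alcohol
Product: 18 (2Z,3R)-6,7-bis(benzyloxy)-2-[4-(benzyloxy)benzylidene]-5-Fl-2,3-dihydro-1-benzofuran-3-ol, via phenol 17 (not isolated)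
Conditions: K2CO3 (0.2 equiv), MeOH–THF, rt; then AuCl (10 mol%), K2CO3 (10 mol%), MeCN, rt
Reagents that add atoms: none
Why: Carbonate-mediated methanolysis cleaves the aryl silyl ether selectively, and AuCl-catalysed anti-hydroalkoxylation of the alkyne by the phenol follows the 5-exo-dig mode established for 2-(1-hydroxyprop-2-ynyl)phenols, giving the (Z)-enol ether (aryl cis to the ring oxygen) without touching the carbinol centre.

**Step 11**
Reactants: 18 (2Z,3R)-2-benzylidene-2,3-dihydrobenzofuran-3-ol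
Product: 20 (2R,4R)-7,8-bis(benzyloxy)-2-ArB-6-Fl-4-hydroxychroman-3-one (2,4-cis ketol), via spiro-epoxide 19 (not isolated)
Conditions: DMDO (acetone solution, 1.1 equiv), CH2Cl2, −78 °C; then PPTS (5 mol%), −78 → 0 °C
Reagents that add atoms: dimethyldioxirane, CC1(C)OO1
Why: Proposed new method: dimethyldioxirane, directed by hydrogen bonding to the free 3-hydroxyl, should epoxidise the electron-rich exocyclic enol ether of 18 on the hydroxyl face to give the spiro epoxy ether 19, whose benzylic C–O bond (cation stabilised by the 4-benzyloxyphenyl group) ionises while the aryloxy oxygen O1 shifts from the acetal carbon to the benzylic carbon and the acetal carbon collapses to the ketone, turning the five-membered furan ring into the six-membered pyranone of 20. The closest known reaction types are the thermal or acid-promoted rearrangement of epoxy ethers to α-alkoxy ketones by 1,2-alkoxy shift and the oxidative five-to-six ring enlargement of furfuryl alcohols (Achmatowicz rearrangement); neither has been applied to a 3-hydroxy-2-benzylidene-2,3-dihydrobenzofuran. The pyran ring is closed by 1,2-migration of O1 (equivalently, opening of the hemiketal-type carbon to the phenoxide and six-membered O-alkylation of the benzylic cation), not by cyclisation of an open chain. The new stereocentre C2 is controlled by the carbinol centre set in step 9: least-motion migration of O1 from the hydroxyl-face epoxide places the aryl group cis to the 4-hydroxyl, and because C2–H is benzylic and α to the ketone any trans isomer can equilibrate to the same 2,4-cis ketol, in which the aryl group and the hydrogen-bonded hydroxyl are both pseudo-equatorial. The step needs O-migration in preference to migration of the carbinol carbon (which would give a 3-aryl-4-hydroxychroman-2-one) and to dehydrative aromatisation to a benzofuran; the para-alkoxy aryl group that localises the cation at the migration terminus, the leaving ability of the phenoxide from the hemiketal-type carbon, the syn epoxide (which cannot undergo epoxide transposition with the neighbouring hydroxyl) and the cold, non-acidic epoxidation should secure this.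

**Step 12**
Reactants: 20 (2R,4R)-4-hydroxychroman-3-one
Product: 21 (2R,3R,4R)-7,8-bis(benzyloxy)-2-ArB-6-Fl-chromane-3,4-diol (2,3-cis-3,4-cis)
Conditions: LiBH(s-Bu)3 (L-Selectride, 3 equiv), THF, −78 °C; aq NH4Cl
Reagents that add atoms: none
Why: Substrate-controlled reduction by the bulky hydride LiBH(s-Bu)3, which attacks flavan-3-ones and α-hydroxy cyclohexanones from the face opposite their pseudo-equatorial α-substituents, should deliver hydride anti to the cis-disposed 2-aryl and 4-oxygen groups and set C3 with its hydroxyl cis to both, while at −78 °C neither α-centre epimerises.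

**Step 13**
Reactants: 21 hexabenzyl ether
Product: 22 (2R,3R,4R)-6-[(2S,4S)-7,8-dihydroxy-2-(4-hydroxyphenyl)chroman-4-yl]-2-(4-hydroxyphenyl)chromane-3,4,7,8-tetrol (target)
Conditions: H2 (1 atm), Pd(OH)2/C, EtOAc–MeOH, rt
Reagents that add atoms: none
Why: Hydrogenolysis of the six aryl benzyl ethers over Pd(OH)2/C under neutral conditions should be much faster than cleavage of the secondary benzylic C4–OH or of the diarylmethine C–C bond; no stereocentre is affected.

**Compound list**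
1 | 1-(2,3,4-trihydroxyphenyl)ethan-1-one (gallacetophenone) | CC(=O)c1ccc(O)c(O)c1O | starting material
2 | 1-[3,4-bis(benzyloxy)-2-hydroxyphenyl]ethan-1-one | CC(=O)c1ccc(OCc2ccccc2)c(OCc2ccccc2)c1O | intermediate
3 | (E)-1-[3,4-bis(benzyloxy)-2-hydroxyphenyl]-3-(dimethylamino)prop-2-en-1-one | CN(C)/C=C/C(=O)c1ccc(OCc2ccccc2)c(OCc2ccccc2)c1O | intermediate
4 | 7,8-bis(benzyloxy)-4H-chromen-4-one | O=c1ccoc2c(OCc3ccccc3)c(OCc3ccccc3)ccc12 | intermediate
5 | [4-(benzyloxy)phenyl]boronic acid | OB(O)c1ccc(OCc2ccccc2)cc1 | starting material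
6 | (2S)-7,8-bis(benzyloxy)-2-[4-(benzyloxy)phenyl]chroman-4-one | O=C1C[C@@H](c2ccc(OCc3ccccc3)cc2)Oc2c(OCc3ccccc3)c(OCc3ccccc3)ccc21 | intermediate
7 | (2S,4S)-7,8-bis(benzyloxy)-2-[4-(benzyloxy)phenyl]chroman-4-ol (2,4-cis) | O[C@H]1C[C@@H](c2ccc(OCc3ccccc3)cc2)Oc2c(OCc3ccccc3)c(OCc3ccccc3)ccc21 | intermediate
8 | 2,3-bis(benzyloxy)benzaldehyde | O=Cc1cccc(OCc2ccccc2)c1OCc1ccccc1 | starting material
9 | 2,3-bis(benzyloxy)phenyl formate | O=COc1cccc(OCc2ccccc2)c1OCc1ccccc1 | intermediate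
10 | 2,3-bis(benzyloxy)phenol | Oc1cccc(OCc2ccccc2)c1OCc1ccccc1 | intermediate
11 | 2,3-bis(benzyloxy)-4-{(2S,4S)-7,8-bis(benzyloxy)-2-[4-(benzyloxy)phenyl]chroman-4-yl}phenol | Oc1ccc([C@@H]2C[C@@H](c7ccc(OCc6ccccc6)cc7)Oc3c(OCc6ccccc6)c(OCc6ccccc6)ccc32)c(OCc6ccccc6)c1OCc6ccccc6 | intermediate
12 | 3,4-bis(benzyloxy)-5-{(2S,4R)-7,8-bis(benzyloxy)-2-[4-(benzyloxy)phenyl]chroman-4-yl}-2-hydroxybenzaldehyde | O=Cc1cc([C@@H]2C[C@@H](c7ccc(OCc6ccccc6)cc7)Oc3c(OCc6ccccc6)c(OCc6ccccc6)ccc32)c(OCc6ccccc6)c(OCc6ccccc6)c1O | intermediate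
13 | 3,4-bis(benzyloxy)-5-Fl-2-[(tert-butyldimethylsilyl)oxy]benzaldehyde (Fl 2S,4R) | O=Cc1cc([C@@H]2C[C@@H](c7ccc(OCc6ccccc6)cc7)Oc3c(OCc6ccccc6)c(OCc6ccccc6)ccc32)c(OCc6ccccc6)c(OCc6ccccc6)c1O[Si](C)(C)C(C)(C)C | intermediate
14 | 1-(benzyloxy)-4-ethynylbenzene | C#Cc1ccc(OCc2ccccc2)cc1 | starting material
15 | ethyl{[4-(benzyloxy)phenyl]ethynyl}zinc, EtZnC≡CArB | CC[Zn]C#Cc1ccc(OCc2ccccc2)cc1 | intermediate
16 | (1S)-1-{3,4-bis(benzyloxy)-5-Fl-2-[(tert-butyldimethylsilyl)oxy]phenyl}-3-[4-(benzyloxy)phenyl]prop-2-yn-1-ol (Fl 2S,4R) | O[C@@H](C#Cc7ccc(OCc6ccccc6)cc7)c1cc([C@@H]2C[C@@H](c7ccc(OCc6ccccc6)cc7)Oc3c(OCc6ccccc6)c(OCc6ccccc6)ccc32)c(OCc6ccccc6)c(OCc6ccccc6)c1O[Si](C)(C)C(C)(C)C | intermediate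
17 | (1S)-1-[3,4-bis(benzyloxy)-5-Fl-2-hydroxyphenyl]-3-[4-(benzyloxy)phenyl]prop-2-yn-1-ol (Fl 2S,4R) | O[C@@H](C#Cc7ccc(OCc6ccccc6)cc7)c1cc([C@@H]2C[C@@H](c7ccc(OCc6ccccc6)cc7)Oc3c(OCc6ccccc6)c(OCc6ccccc6)ccc32)c(OCc6ccccc6)c(OCc6ccccc6)c1O | intermediate
18 | (2Z,3R)-6,7-bis(benzyloxy)-2-[4-(benzyloxy)benzylidene]-5-Fl-2,3-dihydro-1-benzofuran-3-ol (Fl 2S,4R) | O[C@H]1/C(=C/c7ccc(OCc6ccccc6)cc7)Oc5c(OCc6ccccc6)c(OCc6ccccc6)c([C@@H]2C[C@@H](c7ccc(OCc6ccccc6)cc7)Oc3c(OCc6ccccc6)c(OCc6ccccc6)ccc32)cc51 | intermediate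
19 | (2R,3R,3'S)-6,7-bis(benzyloxy)-3'-[4-(benzyloxy)phenyl]-5-Fl-3H-spiro[1-benzofuran-2,2'-oxiran]-3-ol, epoxide oxygen cis to the 3-hydroxyl (Fl 2S,4R) | O[C@H]1[C@@]4(O[C@H]4c7ccc(OCc6ccccc6)cc7)Oc5c(OCc6ccccc6)c(OCc6ccccc6)c([C@@H]2C[C@@H](c7ccc(OCc6ccccc6)cc7)Oc3c(OCc6ccccc6)c(OCc6ccccc6)ccc32)cc51 | intermediate
20 | (2R,4R)-7,8-bis(benzyloxy)-2-[4-(benzyloxy)phenyl]-6-Fl-4-hydroxychroman-3-one, 2,4-cis (Fl 2S,4R) | O[C@H]1C(=O)[C@@H](c7ccc(OCc6ccccc6)cc7)Oc5c(OCc6ccccc6)c(OCc6ccccc6)c([C@@H]2C[C@@H](c7ccc(OCc6ccccc6)cc7)Oc3c(OCc6ccccc6)c(OCc6ccccc6)ccc32)cc51 | intermediate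
21 | (2R,3R,4R)-7,8-bis(benzyloxy)-2-[4-(benzyloxy)phenyl]-6-Fl-chromane-3,4-diol, all-cis (Fl 2S,4R) | O[C@H]1[C@@H](O)[C@@H](c7ccc(OCc6ccccc6)cc7)Oc5c(OCc6ccccc6)c(OCc6ccccc6)c([C@@H]2C[C@@H](c7ccc(OCc6ccccc6)cc7)Oc3c(OCc6ccccc6)c(OCc6ccccc6)ccc32)cc51 | intermediate
22 | (2R,3R,4R)-6-[(2S,4S)-7,8-dihydroxy-2-(4-hydroxyphenyl)chroman-4-yl]-2-(4-hydroxyphenyl)chromane-3,4,7,8-tetrol (CNP0209379.1) | Oc1ccc([C@@H]2C[C@@H](c3cc4c(c(O)c3O)O[C@H](c3ccc(O)cc3)[C@H](O)[C@@H]4O)c3ccc(O)c(O)c3O2)cc1 | target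

**Step count and risks**
Total step count: 13. Longest linear sequence: 12 steps (steps 1–4 and 6–13, from 1).

Steps most likely to fail:

Step 11 (proposed method). What may go wrong: migration of the carbinol carbon instead of O1 (ring enlargement to a lactone), ionisation of the allylic alcohol with aromatisation to a benzofuran before or after epoxidation, or incomplete 2,4-cis control at C2. The fallback uses known chemistry and closes the six-membered ring directly; it sets out from 16 and returns to the route at 21. The propargylic hydroxyl of 16 is silylated (TBSOTf, 2,6-lutidine) to give the bis-silyl ether F1. Semihydrogenation (H2, Pd/CaCO3 poisoned with Pb(OAc)2, quinoline) gives the (Z)-allylic silyl ether F2. Dihydroxylation (OsO4 cat., NMO), syn across the Z-alkene and anti to the allylic silyloxy group, gives the erythro,erythro diol F3. K2CO3 in MeOH frees the phenol to give the phenol diol F4. Mitsunobu etherification (PPh3, DIAD) displaces the more reactive benzylic hydroxyl with inversion and gives the all-cis 4-O-silyl flavan-3-ol F5. Bu4NF in THF then gives 21.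

Step 6. What may go wrong: self-condensation of the flavan-4-yl cation with ring A of unreacted 7, attack ortho instead of para to the phenolic hydroxyl, and erosion of the 2,4-trans selectivity by acid-mediated re-ionisation. The fallback sets out from 7 and returns at 11. The cation is first trapped with phenylmethanethiol (cat. BF3·OEt2, CH2Cl2, −78 °C) as the bench-stable 4-benzylsulfanyl flavan F6, which cannot self-condense. The thiophilic salt AgBF4 (THF, 0 °C) then releases the cation slowly under non-acidic conditions in the presence of 10 to give 11.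

Step 13. What may go wrong: hydrogenolytic loss of the benzylic C4 hydroxyl of the lower unit during debenzylation. The fallback sets out from 21 and returns at 22. The cis-diol is first bridged with t-Bu2Si(OTf)2 and 2,6-lutidine to give the cyclic silylene F7, which holds the benzylic C–O bond in a ring that resists hydrogenolysis. Hydrogenolysis (H2, Pd(OH)2/C) then gives the hexaphenol silylene F8, and buffered fluoride (Bu4NF/AcOH, THF, 0 °C) gives 22.

**Further compounds**
F1 | step 11 | (1S)-O-TBS ether of 16: tert-butyl{(1S)-1-[3,4-bis(benzyloxy)-5-Fl-2-(TBS-oxy)phenyl]-3-ArB-prop-2-yn-1-yloxy}dimethylsilane | CC(C)(C)[Si](C)(C)O[C@@H](C#Cc7ccc(OCc6ccccc6)cc7)c1cc([C@@H]2C[C@@H](c7ccc(OCc6ccccc6)cc7)Oc3c(OCc6ccccc6)c(OCc6ccccc6)ccc32)c(OCc6ccccc6)c(OCc6ccccc6)c1O[Si](C)(C)C(C)(C)C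
F2 | step 11 | (1S,2Z)-1-[3,4-bis(benzyloxy)-5-Fl-2-(TBS-oxy)phenyl]-3-ArB-1-(TBS-oxy)prop-2-ene | CC(C)(C)[Si](C)(C)O[C@@H](/C=C\c7ccc(OCc6ccccc6)cc7)c1cc([C@@H]2C[C@@H](c7ccc(OCc6ccccc6)cc7)Oc3c(OCc6ccccc6)c(OCc6ccccc6)ccc32)c(OCc6ccccc6)c(OCc6ccccc6)c1O[Si](C)(C)C(C)(C)C
F3 | step 11 | (1R,2S,3S)-1-[3,4-bis(benzyloxy)-5-Fl-2-(TBS-oxy)phenyl]-3-ArB-1-(TBS-oxy)propane-2,3-diol (erythro,erythro) | CC(C)(C)[Si](C)(C)O[C@H](c1cc([C@@H]2C[C@@H](c7ccc(OCc6ccccc6)cc7)Oc3c(OCc6ccccc6)c(OCc6ccccc6)ccc32)c(OCc6ccccc6)c(OCc6ccccc6)c1O[Si](C)(C)C(C)(C)C)[C@@H](O)[C@@H](O)c7ccc(OCc6ccccc6)cc7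
F4 | step 11 | (1R,2S,3S)-1-[3,4-bis(benzyloxy)-5-Fl-2-hydroxyphenyl]-3-ArB-1-(TBS-oxy)propane-2,3-diol | CC(C)(C)[Si](C)(C)O[C@H](c1cc([C@@H]2C[C@@H](c7ccc(OCc6ccccc6)cc7)Oc3c(OCc6ccccc6)c(OCc6ccccc6)ccc32)c(OCc6ccccc6)c(OCc6ccccc6)c1O)[C@@H](O)[C@@H](O)c7ccc(OCc6ccccc6)cc7
F5 | step 11 | (2R,3S,4R)-7,8-bis(benzyloxy)-2-ArB-6-Fl-4-(TBS-oxy)chroman-3-ol (all-cis 4-O-TBS ether of 21) | CC(C)(C)[Si](C)(C)O[C@H]1[C@@H](O)[C@@H](c7ccc(OCc6ccccc6)cc7)Oc5c(OCc6ccccc6)c(OCc6ccccc6)c([C@@H]2C[C@@H](c7ccc(OCc6ccccc6)cc7)Oc3c(OCc6ccccc6)c(OCc6ccccc6)ccc32)cc51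
F6 | step 6 | (2S,4R)-4-(benzylsulfanyl)-7,8-bis(benzyloxy)-2-[4-(benzyloxy)phenyl]chromane (2,4-trans) | C(S[C@@H]2C[C@@H](c7ccc(OCc6ccccc6)cc7)Oc3c(OCc6ccccc6)c(OCc6ccccc6)ccc32)c1ccccc1
F7 | step 13 | 3,4-O-(di-tert-butylsilanediyl) derivative of 21 | CC(C)(C)[Si]8(C(C)(C)C)O[C@H]1[C@@H](O8)[C@@H](c7ccc(OCc6ccccc6)cc7)Oc5c(OCc6ccccc6)c(OCc6ccccc6)c([C@@H]2C[C@@H](c7ccc(OCc6ccccc6)cc7)Oc3c(OCc6ccccc6)c(OCc6ccccc6)ccc32)cc51
F8 | step 13 | 3,4-O-(di-tert-butylsilanediyl) derivative of 22 | Oc1ccc([C@@H]2C[C@@H](c3cc4c(c(O)c3O)O[C@H](c3ccc(O)cc3)[C@@H]5O[Si](C(C)(C)C)(C(C)(C)C)O[C@H]45)c3ccc(O)c(O)c3O2)cc1
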